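**Retrosynthetic overview**

1. Rings: A = 2,4-dihydroxyphenyl ketone ring, B = central phenol ring, C/D = benzo and pyran rings of the chromene, E = 4-hydroxyphenyl on C2. The last C–C bond made is C(=O)–C-alpha of the chalcone, by rhodium-catalysed hydroacylation of terminal alkyne 14 (rings B–E) with salicylaldehyde 2 (ring A), followed by global desilylation.
2. Enabling feature: the free 2'-OH of ring A ortho to the ketone carbon. Phenoxide O, C2', C1' and the acyl carbon close a five-membered acylrhodium chelate that allows aldehyde C–H activation and blocks decarbonylation.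
3. Alkyne 14 comes from a Suzuki–Miyaura coupling at the chromene C3–ring B bond: 3-bromochromene 7 plus arylboronate 12 (from 2-bromo-4-iodophenol).
4. Bromide 7 comes from aldehyde 5 (Pinnick oxidation, bromodecarboxylation). Aldehyde 5 comes from an organocatalytic oxa-Michael/aldol domino of 2 with enal 4, which sets C2 as S.
5. Ring order: benzene rings A, B, C and E are bought; pyran ring D is the only ring built (step 3). Building block 2 supplies both resorcinol rings, A and C.

Key step: step 10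

Assumption: the C2 stereocentre of a 2-aryl-2H-chromene is taken to be configurationally stable in the dark, without strong acid and below about 80 °C, so every step after step 3 is kept within these limits.

**Route**

Step 1
Reactants: 1 2,4-dihydroxybenzaldehyde
Product: 2 2-hydroxy-4-(triisopropylsilyloxy)benzaldehyde
Conditions: TIPSCl (1.05 equiv), imidazole, CH2Cl2, 0 °C
Reagents that add atoms: chlorotriisopropylsilane, CC(C)[Si](Cl)(C(C)C)C(C)C
Why: Chemoselective O-silylation; the 4-OH is the more acidic and unhindered phenol, whereas the 2-OH is held in a hydrogen bond to the formyl oxygen, so one equivalent of silyl chloride should react at O4 only.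

Step 2
Reactants: 3 (E)-3-(4-hydroxyphenyl)prop-2-enal
Product: 4 (E)-3-[4-(triisopropylsilyloxy)phenyl]prop-2-enal
Conditions: TIPSCl, imidazole, DMF, rt
Reagents that add atoms: chlorotriisopropylsilane, CC(C)[Si](Cl)(C(C)C)C(C)C
Why: Standard imidazole-mediated phenol silylation, which also prevents the para-phenol from quenching the iminium ion of step 3 as a quinone methide.

Step 3
Reactants: 2 2-hydroxy-4-(triisopropylsilyloxy)benzaldehyde + 4 (E)-3-[4-(triisopropylsilyloxy)phenyl]prop-2-enal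
Product: 5 (S)-7-(triisopropylsilyloxy)-2-[4-(triisopropylsilyloxy)phenyl]-2H-chromene-3-carbaldehyde
Conditions: (R)-α,α-diphenylprolinol trimethylsilyl ether (20 mol%), 2-nitrobenzoic acid (20 mol%), 4 Å molecular sieves, toluene, rt, dark
Reagents that add atoms: none
Why: Amine-catalysed domino oxa-Michael/aldol condensation (iminium then enamine activation): the phenol oxygen of 2 adds to C-beta of the E-iminium ion of 4 on the face anti to the CPh2(OSiMe3) group of the R catalyst, which should set C2 as S, and the enamine then closes ring D by a 6-exo-trig aldol onto the formyl group before dehydration (the antipodal catalyst would give the 2R series).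

Step 4
Reactants: 5 (S)-7-(triisopropylsilyloxy)-2-[4-(triisopropylsilyloxy)phenyl]-2H-chromene-3-carbaldehyde
Product: 6 (S)-7-(triisopropylsilyloxy)-2-[4-(triisopropylsilyloxy)phenyl]-2H-chromene-3-carboxylic acid
Conditions: NaClO2, NaH2PO4, 2-methyl-2-butene, t-BuOH/THF/H2O, 0 °C to rt
Reagents that add atoms: sodium chlorite, [Na+].[O-]Cl=O
Why: Pinnick oxidation of the enal under buffered conditions with an alkene scavenger for HOCl should give the acid without touching the C3=C4 bond, the silyl ethers or C2.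

Step 5
Reactants: 6 (S)-7-(triisopropylsilyloxy)-2-[4-(triisopropylsilyloxy)phenyl]-2H-chromene-3-carboxylic acid
Product: 7 (S)-3-bromo-7-(triisopropylsilyloxy)-2-[4-(triisopropylsilyloxy)phenyl]-2H-chromene
Conditions: NBS (1.05 equiv), LiOAc (10 mol%), MeCN/H2O, 0 °C to rt, dark
Reagents that add atoms: N-bromosuccinimide, O=C1CCC(=O)N1Br
Why: Catalytic Hunsdiecker-type bromodecarboxylation of an electron-rich cinnamic acid: bromonium attack at C3 gives a C4 benzylic cation stabilised by O1 and the 7-silyloxy group, and loss of CO2 restores C3=C4 with bromine on C3, leaving C2 untouched.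

Step 6
Reactants: 8 2-bromo-4-iodophenol
Product: 9 (2-bromo-4-iodophenoxy)triisopropylsilane
Conditions: TIPSCl, imidazole, DMF, rt
Reagents that add atoms: chlorotriisopropylsilane, CC(C)[Si](Cl)(C(C)C)C(C)C
Why: Standard phenol silylation, giving ring B the same protecting group as the other phenols.

Step 7
Reactants: 9 (2-bromo-4-iodophenoxy)triisopropylsilane + 10 ethynyltrimethylsilane
Product: 11 {[3-bromo-4-(triisopropylsilyloxy)phenyl]ethynyl}trimethylsilane
Conditions: Pd(PPh3)2Cl2 (2 mol%), CuI (4 mol%), Et3N, THF, rt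
Reagents that add atoms: none
Why: Sonogashira coupling; oxidative addition of zerovalent palladium into C–I is far faster than into the ortho C–Br bond, so only the position para to oxygen should be alkynylated.

Step 8
Reactants: 11 {[3-bromo-4-(triisopropylsilyloxy)phenyl]ethynyl}trimethylsilane
Product: 12 trimethyl{[3-(4,4,5,5-tetramethyl-1,3,2-dioxaborolan-2-yl)-4-(triisopropylsilyloxy)phenyl]ethynyl}silane
Conditions: B2pin2, Pd(dppf)Cl2 (5 mol%), KOAc, 1,4-dioxane, 85 °C
Reagents that add atoms: bis(pinacolato)diboron, CC1(C)OB(OC1(C)C)B1OC(C)(C)C(C)(C)O1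
Why: Miyaura borylation of the aryl bromide; the weak base KOAc does not activate the product boronate toward homocoupling and leaves the C–SiMe3 and O–Si bonds intact.

Step 9
Reactants: 7 (S)-3-bromo-7-(triisopropylsilyloxy)-2-[4-(triisopropylsilyloxy)phenyl]-2H-chromene + 12 trimethyl{[3-(4,4,5,5-tetramethyl-1,3,2-dioxaborolan-2-yl)-4-(triisopropylsilyloxy)phenyl]ethynyl}silane
Product: 14 (S)-3-[5-ethynyl-2-(triisopropylsilyloxy)phenyl]-7-(triisopropylsilyloxy)-2-[4-(triisopropylsilyloxy)phenyl]-2H-chromene, via trimethylsilylalkyne 13 (not isolated)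
Conditions: Pd(OAc)2 (5 mol%), SPhos (10 mol%), K3PO4, THF/H2O, 45 °C; then MeOH, K2CO3, rt, short contact
Reagents that add atoms: none
Why: Suzuki–Miyaura coupling of the alkenyl bromide with the ortho-substituted arylboronate (a dialkylbiarylphosphine ligand suits hindered partners) forms the C3–ring B bond, and K2CO3/MeOH then cleaves only the alkynyl C–Si bond because aryl triisopropylsilyl ethers methanolyse far more slowly.

Step 10
Reactants: 14 (S)-3-[5-ethynyl-2-(triisopropylsilyloxy)phenyl]-7-(triisopropylsilyloxy)-2-[4-(triisopropylsilyloxy)phenyl]-2H-chromene + 2 2-hydroxy-4-(triisopropylsilyloxy)benzaldehyde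
Product: 15 (E)-1-[2-hydroxy-4-(triisopropylsilyloxy)phenyl]-3-{4-(triisopropylsilyloxy)-3-[(S)-7-(triisopropylsilyloxy)-2-[4-(triisopropylsilyloxy)phenyl]-2H-chromen-3-yl]phenyl}prop-2-en-1-one
Conditions: [RhCl(cod)]2 (2.5 mol%), dppf (5 mol%), Na2CO3 (10 mol%), 2 (1.5 equiv), toluene, 70 °C, dark
Reagents that add atoms: none
Why: Carbonate generates the rhodium phenoxide of 2, and oxidative addition of the neighbouring formyl C–H bond to monovalent rhodium gives a five-membered acyl(hydrido) chelate of trivalent rhodium (Rh, O, C2, C1, acyl C) that resists decarbonylation; the alkyne of 14 then inserts into Rh–H with rhodium on the terminal carbon, and C(acyl)–C(alkenyl) reductive elimination forms the C(=O)–C-alpha bond. The closest known reaction type is the rhodium/diphosphine-catalysed intermolecular hydroacylation of alkynes with salicylaldehydes to 2-alkenoylphenols. No ring is closed and no stereocentre is created; the E geometry follows from syn addition of H and acyl across the triple bond. The step needs linear rather than branched regioselectivity, which the substrate should secure because the terminal carbon is the less hindered one and because in aryl alkynes the acyl group goes to the carbon remote from the (here electron-rich) arene. It also needs chemoselectivity for the alkyne over the trisubstituted C3=C4 bond of ring D, which is too hindered to insert, and C2 is not touched under these near-neutral conditions.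

Step 11
Reactants: 15 (E)-1-[2-hydroxy-4-(triisopropylsilyloxy)phenyl]-3-{4-(triisopropylsilyloxy)-3-[(S)-7-(triisopropylsilyloxy)-2-[4-(triisopropylsilyloxy)phenyl]-2H-chromen-3-yl]phenyl}prop-2-en-1-one
Product: 16 (E)-1-(2,4-dihydroxyphenyl)-3-{4-hydroxy-3-[(S)-7-hydroxy-2-(4-hydroxyphenyl)-2H-chromen-3-yl]phenyl}prop-2-en-1-one
Conditions: tetrabutylammonium fluoride (5 equiv), AcOH (5 equiv), THF, 0 °C to rt
Reagents that add atoms: none
Why: Fluoride-mediated cleavage of the four aryl silyl ethers, buffered with acetic acid so that base does not cyclise the 2'-hydroxychalcone to a flavanone and acid does not ionise the chromene C2–O bond.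

**Compound list**

1 | 2,4-dihydroxybenzaldehyde | O=Cc1ccc(O)cc1O | starting material
2 | 2-hydroxy-4-(triisopropylsilyloxy)benzaldehyde | O=Cc1ccc(O[Si](C(C)C)(C(C)C)C(C)C)cc1O | intermediate
3 | (E)-3-(4-hydroxyphenyl)prop-2-enal | O=C/C=C/c1ccc(O)cc1 | starting material
4 | (E)-3-[4-(triisopropylsilyloxy)phenyl]prop-2-enal | O=C/C=C/c1ccc(O[Si](C(C)C)(C(C)C)C(C)C)cc1 | intermediate
5 | (S)-7-(triisopropylsilyloxy)-2-[4-(triisopropylsilyloxy)phenyl]-2H-chromene-3-carbaldehyde | O=CC1=Cc2ccc(O[Si](C(C)C)(C(C)C)C(C)C)cc2O[C@H]1c1ccc(O[Si](C(C)C)(C(C)C)C(C)C)cc1 | intermediate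
6 | (S)-7-(triisopropylsilyloxy)-2-[4-(triisopropylsilyloxy)phenyl]-2H-chromene-3-carboxylic acid | OC(=O)C1=Cc2ccc(O[Si](C(C)C)(C(C)C)C(C)C)cc2O[C@H]1c1ccc(O[Si](C(C)C)(C(C)C)C(C)C)cc1 | intermediate
7 | (S)-3-bromo-7-(triisopropylsilyloxy)-2-[4-(triisopropylsilyloxy)phenyl]-2H-chromene | BrC1=Cc2ccc(O[Si](C(C)C)(C(C)C)C(C)C)cc2O[C@H]1c1ccc(O[Si](C(C)C)(C(C)C)C(C)C)cc1 | intermediate
8 | 2-bromo-4-iodophenol | Oc1ccc(I)cc1Br | starting material
9 | (2-bromo-4-iodophenoxy)triisopropylsilane | CC(C)[Si](Oc1ccc(I)cc1Br)(C(C)C)C(C)C | intermediate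
10 | ethynyltrimethylsilane | C#C[Si](C)(C)C | starting material
11 | {[3-bromo-4-(triisopropylsilyloxy)phenyl]ethynyl}trimethylsilane | CC(C)[Si](Oc1ccc(C#C[Si](C)(C)C)cc1Br)(C(C)C)C(C)C | intermediate
12 | trimethyl{[3-(4,4,5,5-tetramethyl-1,3,2-dioxaborolan-2-yl)-4-(triisopropylsilyloxy)phenyl]ethynyl}silane | CC(C)[Si](Oc1ccc(C#C[Si](C)(C)C)cc1B1OC(C)(C)C(C)(C)O1)(C(C)C)C(C)C | intermediate
13 | (S)-7-(triisopropylsilyloxy)-2-[4-(triisopropylsilyloxy)phenyl]-3-{2-(triisopropylsilyloxy)-5-[(trimethylsilyl)ethynyl]phenyl}-2H-chromene | C[Si](C)(C)C#Cc1ccc(O[Si](C(C)C)(C(C)C)C(C)C)c(C2=Cc3ccc(O[Si](C(C)C)(C(C)C)C(C)C)cc3O[C@H]2c2ccc(O[Si](C(C)C)(C(C)C)C(C)C)cc2)c1 | intermediate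
14 | (S)-3-[5-ethynyl-2-(triisopropylsilyloxy)phenyl]-7-(triisopropylsilyloxy)-2-[4-(triisopropylsilyloxy)phenyl]-2H-chromene | C#Cc1ccc(O[Si](C(C)C)(C(C)C)C(C)C)c(C2=Cc3ccc(O[Si](C(C)C)(C(C)C)C(C)C)cc3O[C@H]2c2ccc(O[Si](C(C)C)(C(C)C)C(C)C)cc2)c1 | intermediate
15 | (E)-1-[2-hydroxy-4-(triisopropylsilyloxy)phenyl]-3-{4-(triisopropylsilyloxy)-3-[(S)-7-(triisopropylsilyloxy)-2-[4-(triisopropylsilyloxy)phenyl]-2H-chromen-3-yl]phenyl}prop-2-en-1-one | O=C(/C=C/c1ccc(O[Si](C(C)C)(C(C)C)C(C)C)c(C2=Cc3ccc(O[Si](C(C)C)(C(C)C)C(C)C)cc3O[C@H]2c2ccc(O[Si](C(C)C)(C(C)C)C(C)C)cc2)c1)c1ccc(O[Si](C(C)C)(C(C)C)C(C)C)cc1O | intermediate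
16 | (E)-1-(2,4-dihydroxyphenyl)-3-{4-hydroxy-3-[(S)-7-hydroxy-2-(4-hydroxyphenyl)-2H-chromen-3-yl]phenyl}prop-2-en-1-one | O=C(/C=C/c1ccc(O)c(C2=Cc3ccc(O)cc3O[C@H]2c2ccc(O)cc2)c1)c1ccc(O)cc1O | target

**Step count**

Total steps: 11. Longest linear sequence: 7 steps (steps 2, 3, 4, 5, 9, 10, 11; from 3 to 16).

**Steps most likely to fail, with fallbacks**

Step 10. What may go wrong: hydride insertion that places rhodium on the internal alkyne carbon (leading to the branched enone), or rhodium-mediated oligomerisation of the arylacetylene outrunning hydroacylation. The fallback sets out from 14 and returns at 16; it forms the same bond by polar addition at the alcohol oxidation level. Aldehyde 1 would be bis-silylated (TIPSOTf, 2,6-lutidine, CH2Cl2) to 2,4-bis(triisopropylsilyloxy)benzaldehyde F1. Deprotonation of 14 with LiN(SiMe3)2 (THF, −78 °C) and addition to F1 should give the propargylic alcohol F2 as a mixture of carbinol epimers. Hydroxyl-directed trans-hydroalumination with NaAlH2(OCH2CH2OCH3)2 (THF, 0 °C) should give the (E)-allylic alcohol F3. MnO2 (CH2Cl2, rt) should oxidise it to the penta-silylated chalcone F4, and the conditions of step 11 would then convert F4 into 16.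

Step 5. What may go wrong: electrophilic bromination of the silyloxy-activated benzene rings competing with attack at C3, or stalling before loss of CO2. The fallback sets out from 5 and returns at 7; it replaces ipso-bromodecarboxylation by decarbonylation and addition–elimination. Decarbonylation of 5 with stoichiometric RhCl(PPh3)3 (toluene, 80 °C) should give (R)-7-(triisopropylsilyloxy)-2-[4-(triisopropylsilyloxy)phenyl]-2H-chromene F5, which has the same spatial arrangement at C2 and a changed descriptor only because of the priority rules. Pyridinium tribromide (CH2Cl2, −78 °C) should add bromine across the enol-ether-like C3=C4 bond, much faster than arene substitution, to give the trans-3,4-dibromochromane F6. DBU (THF, 0 °C to rt) should then remove HBr through the C4 benzylic cation and loss of H3, giving 7.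

Step 9. What may go wrong: slow transmetalation at the doubly ortho-flanked coupling site, so that protodeboronation of 12 and base-induced loss of aryl silyl groups take over. The fallback sets out from 8 and returns at 14; it carries ring B through the coupling as the small free phenol and silylates afterwards. Sonogashira coupling of unprotected 8 with 10 (same catalyst system as step 7) should give 2-bromo-4-[(trimethylsilyl)ethynyl]phenol F7. Miyaura borylation (B2pin2, Pd(dppf)Cl2, KOAc) should give 2-(4,4,5,5-tetramethyl-1,3,2-dioxaborolan-2-yl)-4-[(trimethylsilyl)ethynyl]phenol F8. Suzuki–Miyaura coupling of F8 with 7 should give the trimethylsilylalkyne phenol F9, K2CO3/MeOH should give the ethynylphenol F10, and TIPSCl/imidazole would return to 14.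

**Further compounds**

F1 | step 10 | 2,4-bis(triisopropylsilyloxy)benzaldehyde | O=Cc1ccc(O[Si](C(C)C)(C(C)C)C(C)C)cc1O[Si](C(C)C)(C(C)C)C(C)C
F2 | step 10 | 1-[2,4-bis(triisopropylsilyloxy)phenyl]-3-{4-(triisopropylsilyloxy)-3-[(S)-7-(triisopropylsilyloxy)-2-[4-(triisopropylsilyloxy)phenyl]-2H-chromen-3-yl]phenyl}prop-2-yn-1-ol (carbinol epimers) | OC(C#Cc1ccc(O[Si](C(C)C)(C(C)C)C(C)C)c(C2=Cc3ccc(O[Si](C(C)C)(C(C)C)C(C)C)cc3O[C@H]2c2ccc(O[Si](C(C)C)(C(C)C)C(C)C)cc2)c1)c1ccc(O[Si](C(C)C)(C(C)C)C(C)C)cc1O[Si](C(C)C)(C(C)C)C(C)C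
F3 | step 10 | (E)-1-[2,4-bis(triisopropylsilyloxy)phenyl]-3-{4-(triisopropylsilyloxy)-3-[(S)-7-(triisopropylsilyloxy)-2-[4-(triisopropylsilyloxy)phenyl]-2H-chromen-3-yl]phenyl}prop-2-en-1-ol (carbinol epimers) | OC(/C=C/c1ccc(O[Si](C(C)C)(C(C)C)C(C)C)c(C2=Cc3ccc(O[Si](C(C)C)(C(C)C)C(C)C)cc3O[C@H]2c2ccc(O[Si](C(C)C)(C(C)C)C(C)C)cc2)c1)c1ccc(O[Si](C(C)C)(C(C)C)C(C)C)cc1O[Si](C(C)C)(C(C)C)C(C)C
F4 | step 10 | (E)-1-[2,4-bis(triisopropylsilyloxy)phenyl]-3-{4-(triisopropylsilyloxy)-3-[(S)-7-(triisopropylsilyloxy)-2-[4-(triisopropylsilyloxy)phenyl]-2H-chromen-3-yl]phenyl}prop-2-en-1-one | O=C(/C=C/c1ccc(O[Si](C(C)C)(C(C)C)C(C)C)c(C2=Cc3ccc(O[Si](C(C)C)(C(C)C)C(C)C)cc3O[C@H]2c2ccc(O[Si](C(C)C)(C(C)C)C(C)C)cc2)c1)c1ccc(O[Si](C(C)C)(C(C)C)C(C)C)cc1O[Si](C(C)C)(C(C)C)C(C)C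
F5 | step 5 | (R)-7-(triisopropylsilyloxy)-2-[4-(triisopropylsilyloxy)phenyl]-2H-chromene | C1=Cc2ccc(O[Si](C(C)C)(C(C)C)C(C)C)cc2O[C@H]1c1ccc(O[Si](C(C)C)(C(C)C)C(C)C)cc1
F6 | step 5 | (2S)-3,4-dibromo-7-(triisopropylsilyloxy)-2-[4-(triisopropylsilyloxy)phenyl]chromane (expected 2,3-trans-3,4-trans isomer) | Br[C@@H]1[C@@H](Br)c2ccc(O[Si](C(C)C)(C(C)C)C(C)C)cc2O[C@H]1c1ccc(O[Si](C(C)C)(C(C)C)C(C)C)cc1
F7 | step 9 | 2-bromo-4-[(trimethylsilyl)ethynyl]phenol | Oc1ccc(C#C[Si](C)(C)C)cc1Br
F8 | step 9 | 2-(4,4,5,5-tetramethyl-1,3,2-dioxaborolan-2-yl)-4-[(trimethylsilyl)ethynyl]phenol | Oc1ccc(C#C[Si](C)(C)C)cc1B1OC(C)(C)C(C)(C)O1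
F9 | step 9 | 2-[(S)-7-(triisopropylsilyloxy)-2-[4-(triisopropylsilyloxy)phenyl]-2H-chromen-3-yl]-4-[(trimethylsilyl)ethynyl]phenol | C[Si](C)(C)C#Cc1ccc(O)c(C2=Cc3ccc(O[Si](C(C)C)(C(C)C)C(C)C)cc3O[C@H]2c2ccc(O[Si](C(C)C)(C(C)C)C(C)C)cc2)c1
F10 | step 9 | 4-ethynyl-2-[(S)-7-(triisopropylsilyloxy)-2-[4-(triisopropylsilyloxy)phenyl]-2H-chromen-3-yl]phenol | C#Cc1ccc(O)c(C2=Cc3ccc(O[Si](C(C)C)(C(C)C)C(C)C)cc3O[C@H]2c2ccc(O[Si](C(C)C)(C(C)C)C(C)C)cc2)c1
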